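Everything rests on cutting the C3–C4 bond of the butyrolactone (ring atoms O1, C2 carbonyl, C3, C4, C5). The chain C2–C3–C4–C5 is a 1,4-dioxygenated succinate-type unit whose two adjacent ring carbons each hold an arylmethyl group, so the cut gives two 3-arylpropanoyl halves. These are joined by oxidative cross-coupling of two lithium enolates, one being an (S)-4-benzyloxazolidinone imide (3,4,5-trimethoxyphenyl half), the other a tert-butyl ester (3,4-dimethoxyphenyl half); the single operation builds the whole carbon skeleton and fixes C4. Imide reduction, lactonisation and base equilibration of enolisable C3 then give the trans (3R,4R) lactone.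

Key step: step 3

Remark on the chemistry: the lactone labels O1, C2 (carbonyl), C3 (bearing the 3,4-dimethoxybenzyl group), C4 (bearing the 3,4,5-trimethoxybenzyl group) and C5 (oxymethylene) are also used for the matching carbons of open-chain precursors; because C3 is corrected by equilibration at the end, the coupled product, the hydroxy ester and the crude lactone are carried as C3 epimer mixtures; LiN(iPr)2 is taken from a commercial solution.

Step 1
Reactants: 1 3-(3,4,5-trimethoxyphenyl)propanoic acid; 2 (S)-4-benzyl-2-oxazolidinone
Product: 4 (S)-4-benzyl-3-[3-(3,4,5-trimethoxyphenyl)propanoyl]oxazolidin-2-one (fragment 1), via mixed pivalic anhydride 3 (not isolated)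
Conditions: PivCl, Et3N, THF, −20 °C; then LiCl, 2, −20 °C to rt
Reagents that add atoms: pivaloyl chloride, CC(C)(C)C(Cl)=O (pivaloyl group carried only in intermediate 3; no reagent atom remains in 4)
Why: Pivaloyl chloride converts the triethylammonium carboxylate of 1 into mixed anhydride 3, whose unhindered 3-arylpropanoyl carbonyl is then attacked by the LiCl/Et3N-activated oxazolidinone nitrogen (mixed-anhydride N-acylation of an oxazolidinone), a mild operation that creates no stereocentre and leaves the (S) centre of the auxiliary untouched.

Step 2
Reactants: 5 3-(3,4-dimethoxyphenyl)propanoic acid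
Product: 6 tert-butyl 3-(3,4-dimethoxyphenyl)propanoate (fragment 2)
Conditions: Boc2O, DMAP (cat.), t-BuOH, 35 °C
Reagents that add atoms: tert-butanol, CC(C)(C)O; di-tert-butyl dicarbonate, CC(C)(C)OC(=O)OC(=O)OC(C)(C)C (the tert-butoxy group of 6 can come from either)
Why: Boc2O activates the acid as a mixed carbonic anhydride, DMAP turns this into an acylpyridinium ion and tert-butanol captures it (DMAP-catalysed tert-butyl esterification, a Steglich-type acyl transfer), which forms the hindered ester without any carbocation that could alkylate the electron-rich dimethoxyarene and gives a coupling partner that resists self-condensation.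

Step 3
Reactants: 4 (S)-4-benzyl-3-[3-(3,4,5-trimethoxyphenyl)propanoyl]oxazolidin-2-one (fragment 1); 6 tert-butyl 3-(3,4-dimethoxyphenyl)propanoate (fragment 2)
Product: 9 tert-butyl (3R)-3-[(4S)-4-benzyl-2-oxooxazolidine-3-carbonyl]-2-(3,4-dimethoxybenzyl)-4-(3,4,5-trimethoxyphenyl)butanoate (epimer mixture at the ester α-carbon), via imide lithium Z-enolate 7 (not isolated), via ester lithium enolate 8 (not isolated)
Conditions: 4 (1 equiv), 6 (1.5 equiv), LiN(iPr)2 (2.6 equiv), THF, −78 °C; then Fe(acac)3 (2.5 equiv), −78 °C to rt
Reagents that add atoms: lithium diisopropylamide, LiN(iPr)2, [Li]N(C(C)C)C(C)C (lithium carried only in intermediates 7 and 8; no reagent atom remains in 9)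
Why: LiN(iPr)2 converts both carbonyl compounds into their lithium enolates 7 and 8, Fe(acac)3 (trivalent iron) then removes one electron from the enolate pair, most plausibly from the ester enolate inside a mixed aggregate, the α-carbonyl radical so formed adds to the still metal-bound imide enolate, and a second equivalent of oxidant takes the radical anion of the adduct to the neutral 1,4-dicarbonyl compound, so that the future C3–C4 bond and the complete carbon skeleton arise together. The closest known reaction type is the intermolecular oxidative cross-coupling of two different preformed lithium enolates (an N-acyl oxazolidinone plus an ester or ketone) promoted by soluble trivalent iron or divalent copper salts, an established way to unsymmetrical succinate derivatives. No ring is closed in this step; the lactone ring is closed only in step 5 through the O1–C2 acyl bond. At the imide α-carbon (future C4) the benzyl substituent of the auxiliary covers one face of the lithium-chelated Z-enolate 7, the incoming carbon therefore bonds to the uncovered face, the same one that an alkyl halide would attack, and this corresponds to R, whereas the new centre at the ester α-carbon (future C3) is formed without useful control and is deliberately left as an epimer mixture. Two selectivities are required, hetero- rather than homo-dimerisation, which should follow from the unlike aggregation and ease of oxidation of an imide and an ester enolate and is helped by the excess of inexpensive 6, and face selectivity at the imide carbon, which the auxiliary provides; neither aryl ring carries a free hydroxyl group, so the oxidant has no phenol to attack.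

Step 4
Reactants: 9 tert-butyl (3R)-3-[(4S)-4-benzyl-2-oxooxazolidine-3-carbonyl]-2-(3,4-dimethoxybenzyl)-4-(3,4,5-trimethoxyphenyl)butanoate (epimer mixture at the ester α-carbon)
Product: 10 tert-butyl (3R)-2-(3,4-dimethoxybenzyl)-3-(hydroxymethyl)-4-(3,4,5-trimethoxyphenyl)butanoate (epimer mixture at the ester α-carbon)
Conditions: LiBH4, H2O (1 equiv), Et2O/THF, 0 °C
Reagents that add atoms: none
Why: LiBH4 activated by one equivalent of water attacks the electrophilic exocyclic imide carbonyl far faster than the hindered tert-butyl ester (chemoselective reductive cleavage of an N-acyl oxazolidinone), so that carbon becomes the C5 oxymethylene, the auxiliary is released for recovery, and C4, which the non-basic hydride does not enolise at 0 °C, should keep its R configuration.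

Step 5
Reactants: 10 tert-butyl (3R)-2-(3,4-dimethoxybenzyl)-3-(hydroxymethyl)-4-(3,4,5-trimethoxyphenyl)butanoate (epimer mixture at the ester α-carbon)
Product: 12 (3R,4R)-3-(3,4-dimethoxybenzyl)-4-(3,4,5-trimethoxybenzyl)dihydrofuran-2(3H)-one (trans lactone; target CNP0404830.1), via lactone C3-epimer mixture 11 (not isolated)
Conditions: CF3CO2H, CH2Cl2, 0 °C to rt; evaporate; then DBU, PhMe, 80 °C
Reagents that add atoms: none
Why: CF3CO2H cleaves the tert-butyl ester by alkyl–oxygen fission with loss of isobutene and the freed γ-hydroxy acid closes through the O1–C2 bond to the five-membered lactone (acid-mediated lactonisation, 5-exo-trig) without touching C4, after which DBU reversibly enolises only the lactone α-carbon C3 (thermodynamic base epimerisation), so both C3 epimers should converge on the more stable 3,4-trans lactone, which sets C3 as R while the non-enolisable C4 stays R.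

Compound list
1 | 3-(3,4,5-trimethoxyphenyl)propanoic acid | COc1cc(CCC(=O)O)cc(OC)c1OC | starting material
2 | (S)-4-benzyl-2-oxazolidinone | O=C1N[C@@H](Cc2ccccc2)CO1 | starting material
3 | mixed anhydride of 1 with pivalic acid (formed in the flask) | COc1cc(CCC(=O)OC(=O)C(C)(C)C)cc(OC)c1OC | intermediate
4 | (S)-4-benzyl-3-[3-(3,4,5-trimethoxyphenyl)propanoyl]oxazolidin-2-one (fragment 1) | COc1cc(CCC(=O)N2[C@@H](Cc3ccccc3)COC2=O)cc(OC)c1OC | intermediate
5 | 3-(3,4-dimethoxyphenyl)propanoic acid | COc1ccc(CCC(=O)O)cc1OC | starting material
6 | tert-butyl 3-(3,4-dimethoxyphenyl)propanoate (fragment 2) | COc1ccc(CCC(=O)OC(C)(C)C)cc1OC | intermediate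
7 | lithium Z-enolate of 4 (formed in the flask) | COc1cc(C/C=C(\O[Li])N2[C@@H](Cc3ccccc3)COC2=O)cc(OC)c1OC | intermediate
8 | lithium enolate of 6 (formed in the flask, geometry not specified) | COc1ccc(CC=C(O[Li])OC(C)(C)C)cc1OC | intermediate
9 | tert-butyl (3R)-3-[(4S)-4-benzyl-2-oxooxazolidine-3-carbonyl]-2-(3,4-dimethoxybenzyl)-4-(3,4,5-trimethoxyphenyl)butanoate, epimer mixture at the ester α-carbon | COc1ccc(CC(C(=O)OC(C)(C)C)[C@H](C(=O)N3[C@@H](Cc4ccccc4)COC3=O)Cc2cc(OC)c(OC)c(OC)c2)cc1OC | intermediate
10 | tert-butyl (3R)-2-(3,4-dimethoxybenzyl)-3-(hydroxymethyl)-4-(3,4,5-trimethoxyphenyl)butanoate, epimer mixture at the ester α-carbon | COc1ccc(CC(C(=O)OC(C)(C)C)[C@H](CO)Cc2cc(OC)c(OC)c(OC)c2)cc1OC | intermediate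
11 | (4R)-3-(3,4-dimethoxybenzyl)-4-(3,4,5-trimethoxybenzyl)dihydrofuran-2(3H)-one, cis and trans mixture at C3 (formed in the flask) | COc1ccc(CC2C(=O)OC[C@@H]2Cc2cc(OC)c(OC)c(OC)c2)cc1OC | intermediate
12 | (3R,4R)-3-(3,4-dimethoxybenzyl)-4-(3,4,5-trimethoxybenzyl)dihydrofuran-2(3H)-one, trans lactone, CNP0404830.1 | COc1ccc(C[C@H]2C(=O)OC[C@@H]2Cc2cc(OC)c(OC)c(OC)c2)cc1OC | target

Total step count: 5
Longest linear sequence: 4 steps (1 to 4 to 9 to 10 to 12; the branch 5 to 6 to 9 is equally long)

Steps most likely to fail

Step 3 (oxidative heterocoupling). The process at risk is homo-dimerisation of either enolate competing with the cross-coupling, incomplete oxidation with proton return to 4 and 6, or loss of face control if the lithium chelate of the imide enolate is disturbed. Changing the oxidant to Cu(2-ethylhexanoate)2 (divalent copper) would only adjust conditions; the fallback proper replaces the radical coupling by two polar alkylations. It sets out from 4 and proceeds as follows: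
- The sodium enolate of 4 (NaN(SiMe3)2, THF, −78 °C) is alkylated with tert-butyl bromoacetate on the face remote from the auxiliary benzyl group (Evans alkylation), which should give tert-butyl (3R)-3-[(4S)-4-benzyl-2-oxooxazolidine-3-carbonyl]-4-(3,4,5-trimethoxyphenyl)butanoate F1.
- LiBH4/H2O reduction as in step 4 should give tert-butyl (3R)-3-(hydroxymethyl)-4-(3,4,5-trimethoxyphenyl)butanoate F2.
- CF3CO2H in CH2Cl2 should close this to (4R)-4-(3,4,5-trimethoxybenzyl)dihydrofuran-2(3H)-one F3.
- The lithium enolate of F3 (LiN(SiMe3)2, THF, −78 °C) is alkylated with 3,4-dimethoxybenzyl bromide anti to the C4 substituent, which should give the trans lactone directly.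

The fallback comes back to the route at 12.

Step 4 (imide reduction). The process at risk is hydride attack at the endocyclic carbamate carbonyl with opening of the auxiliary ring, favoured by the crowding around the exocyclic carbonyl, or over-reduction if some lactone forms in the flask. The fallback sets out from 9. LiOH/H2O2 in THF/H2O at 0 °C cleaves the exocyclic acyl group selectively and should give (2R)-4-tert-butoxy-3-(3,4-dimethoxybenzyl)-4-oxo-2-(3,4,5-trimethoxybenzyl)butanoic acid F4 (both epimers at the ester α-carbon), with the auxiliary recovered. BH3·SMe2 in THF at 0 °C then reduces the free carboxylic acid in preference to the tert-butyl ester. The fallback comes back to the route at 10.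

Step 5 (lactonisation and epimerisation). The process at risk is Friedel–Crafts tert-butylation of the electron-rich aryl rings by the tert-butyl cation during acidolysis, or incomplete equilibration that leaves cis lactone. The fallback sets out from 10 and avoids acid altogether. Catalytic KOtBu in THF at 0 °C to rt converts the alcohol into its alkoxide, which attacks the ester carbonyl (acyl–oxygen cleavage with expulsion of tert-butanol, no carbocation). The same basic medium, followed if needed by DBU in warm toluene, equilibrates C3. This way passes through 11 in the flask, makes no new compound (F0) and comes back to the route at 12.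

Further compounds
F1 | step 3 | tert-butyl (3R)-3-[(4S)-4-benzyl-2-oxooxazolidine-3-carbonyl]-4-(3,4,5-trimethoxyphenyl)butanoate | CC(C)(C)OC(=O)C[C@H](C(=O)N1[C@@H](Cc2ccccc2)COC1=O)Cc1cc(OC)c(OC)c(OC)c1
F2 | step 3 | tert-butyl (3R)-3-(hydroxymethyl)-4-(3,4,5-trimethoxyphenyl)butanoate | CC(C)(C)OC(=O)C[C@H](CO)Cc1cc(OC)c(OC)c(OC)c1
F3 | step 3 | (4R)-4-(3,4,5-trimethoxybenzyl)dihydrofuran-2(3H)-one | O=C1OC[C@H](Cc2cc(OC)c(OC)c(OC)c2)C1
F4 | step 4 | (2R)-4-tert-butoxy-3-(3,4-dimethoxybenzyl)-4-oxo-2-(3,4,5-trimethoxybenzyl)butanoic acid, both epimers at the ester α-carbon | COc1ccc(CC(C(=O)OC(C)(C)C)[C@H](C(=O)O)Cc2cc(OC)c(OC)c(OC)c2)cc1OC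
F0 | step 5 | none | none
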